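**Plan**
1. Retrosynthesis: after both phenols are benzylated, one radical event cuts two bonds at once, the lactone C4–C5 bond (ring CH bearing the syringylmethyl group to the O–CH2 carbon) and the bond from the exocyclic CH2 on C4 to the syringyl ring. The open ester left over is cut at O–CH2 (acid plus a one-carbon unit) and at C3–CH2Ar (crotonyl imide plus benzylic bromide).
2. Enabling feature: C5 is a CH2 on the ring oxygen O1 of an ester, so it can be generated as an acyloxymethyl radical from a halomethyl ester. C4 carries an exocyclic benzylic CH2, so C4 plus that CH2 can be a vinyl group; 5-exo attack of C5 on C4 closes the lactone ring and puts the spin on the carbon that must take the syringyl ring.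
3. Forward order: crotonyl imide, deconjugative alkylation with the guaiacyl bromide, acid, chloromethyl ester, nickel-catalysed reductive ring closure with arylation by the protected syringyl bromide, hydrogenolysis. The lactone is the only ring made; both arenes are bought.
4. Stereochemistry: C3 comes from the (R)-4-benzyl-oxazolidinone auxiliary in the alkylation; C4 comes from C3 in the ring closure (trans, substrate control). No base is used after the ring closure, so neither centre can epimerise.

Key step: step 7

Remark: 4-bromo-2,6-dimethoxyphenol, 4-(benzyloxy)-3-methoxybenzyl alcohol, (R)-4-benzyl-2-oxazolidinone and chloromethyl chlorosulfate are taken as purchasable.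

**Step 1**
Reactants: 1 (R)-4-benzyl-2-oxazolidinone; 2 (E)-but-2-enoyl chloride
Product: 4 (R)-4-benzyl-3-[(E)-but-2-enoyl]oxazolidin-2-one, via N-lithio oxazolidinone 3 (not isolated)
Conditions: n-BuLi, THF, −78 °C; then 2, −78 to 0 °C
Reagents that add atoms: none
Why: N-acylation of the lithiated oxazolidinone by an acid chloride (Evans imide formation); no stereocentre is touched.

**Step 2**
Reactants: 5 4-(benzyloxy)-3-methoxybenzyl alcohol
Product: 6 4-(benzyloxy)-3-methoxybenzyl bromide
Conditions: PBr3 (0.4 equiv), CH2Cl2, 0 °C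
Reagents that add atoms: phosphorus tribromide, BrP(Br)Br
Why: Conversion of an electron-rich benzylic alcohol into the bromide via its phosphite ester (SN2 by bromide); aryl benzyl and methyl ethers are inert at 0 °C.

**Step 3**
Reactants: 4 (R)-4-benzyl-3-[(E)-but-2-enoyl]oxazolidin-2-one; 6 4-(benzyloxy)-3-methoxybenzyl bromide
Product: 8 (R)-4-benzyl-3-[(R)-2-[4-(benzyloxy)-3-methoxybenzyl]but-3-enoyl]oxazolidin-2-one, via sodium dienolate 7 (not isolated)
Conditions: NaN(SiMe3)2 (1.1 equiv), THF, −78 °C; then 6 (1.5 equiv), −78 to −45 °C; AcOH quench at −78 °C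
Reagents that add atoms: none
Why: Evans asymmetric alkylation in its deconjugative form: gamma-deprotonation of the s-cis crotonyl imide gives the chelated Z(O)-dienolate 7, which should react at the alpha carbon on the face away from the benzyl group of the auxiliary, so the (R)-auxiliary sets the (R) centre; the cold acidic quench keeps the double bond out of conjugation.

**Step 4**
Reactants: 8 (R)-4-benzyl-3-[(R)-2-[4-(benzyloxy)-3-methoxybenzyl]but-3-enoyl]oxazolidin-2-one
Product: 10 (R)-2-[4-(benzyloxy)-3-methoxybenzyl]but-3-enoic acid, via lithium peroxycarboxylate 9 (not isolated)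
Conditions: LiOH, 30% H2O2, THF/H2O 3:1, 0 °C; aq Na2SO3; then 1 M HCl
Reagents that add atoms: hydrogen peroxide, OO
Why: Hydroperoxide cleavage of an Evans imide: the hydroperoxide anion attacks the exocyclic acyl carbonyl selectively and sulfite reduces peracid salt 9 to the acid; the weakly basic peroxide at 0 °C should leave the alpha centre and the beta,gamma double bond in place, and auxiliary 1 is recovered.

**Step 5**
Reactants: 10 (R)-2-[4-(benzyloxy)-3-methoxybenzyl]but-3-enoic acid
Product: 11 chloromethyl (R)-2-[4-(benzyloxy)-3-methoxybenzyl]but-3-enoate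
Conditions: ClCH2OSO2Cl (1.2 equiv), NaHCO3, Bu4NHSO4 (10 mol%), CH2Cl2/H2O, 0 °C to rt
Reagents that add atoms: chloromethyl chlorosulfate, ClCOS(=O)(=O)Cl
Why: Phase-transfer O-alkylation of the carboxylate (SN2 at CH2 with chlorosulfate as leaving group); the near-neutral two-phase medium cannot enolise the ester, so C2 should keep its configuration.

**Step 6**
Reactants: 12 4-bromo-2,6-dimethoxyphenol
Product: 13 2-(benzyloxy)-5-bromo-1,3-dimethoxybenzene
Conditions: BnBr, K2CO3, DMF, rt
Reagents that add atoms: benzyl bromide, BrCc1ccccc1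
Why: Williamson etherification of the phenol; the aryl bromide is untouched.

**Step 7**
Reactants: 11 chloromethyl (R)-2-[4-(benzyloxy)-3-methoxybenzyl]but-3-enoate; 13 2-(benzyloxy)-5-bromo-1,3-dimethoxybenzene
Product: 17 (3R,4R)-3-[4-(benzyloxy)-3-methoxybenzyl]-4-[4-(benzyloxy)-3,5-dimethoxybenzyl]dihydrofuran-2(3H)-one, via iodomethyl ester 14 (not isolated), via acyloxymethyl radical 15 (not isolated), via lactonylmethyl radical 16 (not isolated)
Conditions: NiBr2·dme (dme = MeOCH2CH2OMe, 5 mol%), 4,4'-di-tert-butyl-2,2'-bipyridine (6 mol%), NaI (25 mol%), Mn powder (3 equiv), 13 (1.5 equiv), DMA (0.02 M), 60 °C, 11 added by syringe pump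
Reagents that add atoms: none
Why: Proposed new method: NaI turns 11 into iodomethyl ester 14, from which monovalent nickel abstracts iodine to give acyloxymethyl radical 15; 15 closes onto the vinyl group to give primary radical 16, which is captured by the arylnickel bromide formed from 13 and zerovalent nickel, and reductive elimination from trivalent nickel forms the CH2–aryl bond while Mn returns nickel to the zerovalent state. The closest known reaction type is the nickel-catalysed reductive cyclisation–arylation of alkene-tethered alkyl halides with aryl halides (cross-electrophile coupling with a radical ring closure), together with nickel-catalysed arylation of alpha-acyloxyalkyl halides; a halomethyl ester whose radical must close through the ester linkage is a new substrate class. The lactone ring is closed in the 5-exo-trig mode by attack of the O–CH2 radical carbon on the internal vinyl carbon, the 6-endo mode being disfavoured stereoelectronically. The new centre C4 is controlled by C3: in the chair-like (Beckwith–Houk) transition state of this 4-substituted hexenyl-type radical the arylmethyl group sits pseudo-equatorial, so the new exocyclic CH2 should end up trans to it, which is the (3R,4R) relationship. The step needs ring closure to outrun capture of 15 by arylnickel, and the closure is slowed by the need for the s-cis ester rotamer; low nickel loading, high dilution, slow addition of 11, the polar solvent DMA (which favours the more polar s-cis rotamer), 60 °C and the degenerate iodine exchange between 15 and 14 all work for ring closure. Mn in place of Zn avoids direct metal insertion into the reactive C–I bond, and the base-free medium leaves C3 and the double bond position untouched before closure.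

**Step 8**
Reactants: 17 (3R,4R)-3-[4-(benzyloxy)-3-methoxybenzyl]-4-[4-(benzyloxy)-3,5-dimethoxybenzyl]dihydrofuran-2(3H)-one
Product: 18 (3R,4R)-3-(4-hydroxy-3-methoxybenzyl)-4-(4-hydroxy-3,5-dimethoxybenzyl)dihydrofuran-2(3H)-one
Conditions: H2 (1 atm), 10% Pd/C, EtOAc/EtOH, rt
Reagents that add atoms: none
Why: Hydrogenolysis of both aryl benzyl ethers over Pd/C; the lactone, the methyl ethers and the benzylic C–C bonds are stable, and the neutral medium cannot epimerise C3.

**Compound list**
1 | (R)-4-benzyl-2-oxazolidinone | O=C1N[C@H](Cc2ccccc2)CO1 | starting material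
2 | (E)-but-2-enoyl chloride (crotonyl chloride) | C/C=C/C(Cl)=O | starting material
3 | N-lithio derivative of 1 | [Li]N1[C@H](Cc2ccccc2)COC1=O | intermediate
4 | (R)-4-benzyl-3-[(E)-but-2-enoyl]oxazolidin-2-one | C/C=C/C(=O)N1[C@H](Cc2ccccc2)COC1=O | intermediate
5 | 4-(benzyloxy)-3-methoxybenzyl alcohol | COc1cc(CO)ccc1OCc1ccccc1 | starting material
6 | 4-(benzyloxy)-3-methoxybenzyl bromide | COc1cc(CBr)ccc1OCc1ccccc1 | intermediate
7 | sodium Z(O)-dienolate of 4 | [Na+].[O-]/C(=C\C=C)N1[C@H](Cc2ccccc2)COC1=O | intermediate
8 | (R)-4-benzyl-3-[(R)-2-[4-(benzyloxy)-3-methoxybenzyl]but-3-enoyl]oxazolidin-2-one | C=C[C@@H](Cc1ccc(OCc2ccccc2)c(OC)c1)C(=O)N3[C@H](Cc4ccccc4)COC3=O | intermediate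
9 | lithium (R)-2-[4-(benzyloxy)-3-methoxybenzyl]but-3-eneperoxoate | C=C[C@@H](Cc1ccc(OCc2ccccc2)c(OC)c1)C(=O)O[O-].[Li+] | intermediate
10 | (R)-2-[4-(benzyloxy)-3-methoxybenzyl]but-3-enoic acid | C=C[C@@H](Cc1ccc(OCc2ccccc2)c(OC)c1)C(=O)O | intermediate
11 | chloromethyl (R)-2-[4-(benzyloxy)-3-methoxybenzyl]but-3-enoate | C=C[C@@H](Cc1ccc(OCc2ccccc2)c(OC)c1)C(=O)OCCl | intermediate
12 | 4-bromo-2,6-dimethoxyphenol | COc1cc(Br)cc(OC)c1O | starting material
13 | 2-(benzyloxy)-5-bromo-1,3-dimethoxybenzene | COc1cc(Br)cc(OC)c1OCc1ccccc1 | intermediate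
14 | iodomethyl (R)-2-[4-(benzyloxy)-3-methoxybenzyl]but-3-enoate | C=C[C@@H](Cc1ccc(OCc2ccccc2)c(OC)c1)C(=O)OCI | intermediate
15 | [(R)-2-[4-(benzyloxy)-3-methoxybenzyl]but-3-enoyl]oxymethyl radical | C=C[C@@H](Cc1ccc(OCc2ccccc2)c(OC)c1)C(=O)O[CH2] | intermediate
16 | [(3R,4R)-4-[4-(benzyloxy)-3-methoxybenzyl]-5-oxooxolan-3-yl]methyl radical | COc1cc(C[C@H]2C(=O)OC[C@@H]2[CH2])ccc1OCc1ccccc1 | intermediate
17 | (3R,4R)-3-[4-(benzyloxy)-3-methoxybenzyl]-4-[4-(benzyloxy)-3,5-dimethoxybenzyl]dihydrofuran-2(3H)-one | COc1cc(C[C@H]2C(=O)OC[C@@H]2Cc2cc(OC)c(OCc3ccccc3)c(OC)c2)ccc1OCc1ccccc1 | intermediate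
18 | (3R,4R)-3-(4-hydroxy-3-methoxybenzyl)-4-(4-hydroxy-3,5-dimethoxybenzyl)dihydrofuran-2(3H)-one | COc1cc(C[C@H]2C(=O)OC[C@@H]2Cc2cc(OC)c(O)c(OC)c2)ccc1O | target

Total step count: 8. Longest linear sequence: 6 steps (steps 1, 3, 4, 5, 7, 8).

**Steps most likely to fail**

Step 7. Radical 15 may be captured by arylnickel before it closes the ring, because rotation of the ester into the s-cis form is slow; this would give the open aryl-methyl ester. Facial selectivity of the ring closure may also be modest, and a nickel hydride may move the double bond into conjugation. The fallback gives up the radical ring closure and builds the same protected lactone by the classical alkylation of a preformed lactone; it sets out from bromide 6 and comes back to the route at 17. Stobbe condensation of commercial 4-(benzyloxy)-3,5-dimethoxybenzaldehyde with dimethyl succinate (NaOMe, MeOH, reflux, then acid) should give (E)-4-[4-(benzyloxy)-3,5-dimethoxyphenyl]-3-(methoxycarbonyl)but-3-enoic acid F1. Asymmetric hydrogenation ([Rh(cod)2]BF4, a chiral DuPhos-type bisphosphine, H2, MeOH; the ligand antipode that delivers the R acid is fixed in a test run) should give (R)-4-[4-(benzyloxy)-3,5-dimethoxyphenyl]-3-(methoxycarbonyl)butanoic acid F2. Reduction of its potassium salt with Ca(BH4)2 (from CaCl2 and NaBH4, EtOH) should give (R)-4-[4-(benzyloxy)-3,5-dimethoxyphenyl]-3-(hydroxymethyl)butanoic acid F3, which on acidification closes to (R)-4-[4-(benzyloxy)-3,5-dimethoxybenzyl]dihydrofuran-2(3H)-one F4. LiN(SiMe3)2 (THF, −78 °C) gives the lithium enolate of the lactone F5, which 6 should alkylate anti to the C4 substituent to give trans lactone 17.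

Step 3. The dienolate may be alkylated at the gamma carbon or twice, the double bond may drift into conjugation in the basic medium, and the facial bias may be eroded. The fallback avoids the dienolate by alkylating a saturated imide and unveiling the vinyl group afterwards; it sets out from 1 and 6 and comes back at 8. Opening of gamma-butyrolactone with PhSeNa (from PhSeSePh and NaBH4; DMF, 120 °C) gives 4-(phenylselanyl)butanoic acid F6. DCC and DMAP (CH2Cl2) join it to 1 to give (R)-4-benzyl-3-[4-(phenylselanyl)butanoyl]oxazolidin-2-one F7. NaN(SiMe3)2 (THF, −78 °C) gives the sodium Z-enolate of this imide F8, which 6 alkylates on the face away from the auxiliary benzyl group to give (R)-4-benzyl-3-[(R)-2-[4-(benzyloxy)-3-methoxybenzyl]-4-(phenylselanyl)butanoyl]oxazolidin-2-one F9. H2O2 with pyridine (CH2Cl2, 0 °C to rt) oxidises it to the selenoxide F10, whose syn elimination can take a hydrogen only from C3 and so should give 8 with the alpha centre untouched.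

Step 4. The basic peroxide may epimerise C2 or move the double bond into conjugation, or hydroxide may open the ring carbonyl of the auxiliary. The fallback removes the auxiliary by reduction and reoxidises under buffered conditions; it sets out from 8 and comes back at 10. LiBH4 (Et2O with 1 equiv H2O, 0 °C) should give (R)-2-[4-(benzyloxy)-3-methoxybenzyl]but-3-en-1-ol F11 and free 1. TEMPO (cat.), NaOCl (cat.) and NaClO2 in MeCN/phosphate buffer (pH 6.7, 35 °C) oxidise it through (R)-2-[4-(benzyloxy)-3-methoxybenzyl]but-3-enal F12, which is consumed as it forms, to acid 10.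

**Further compounds**
F1 | step 7 | (E)-4-[4-(benzyloxy)-3,5-dimethoxyphenyl]-3-(methoxycarbonyl)but-3-enoic acid | COC(=O)/C(CC(=O)O)=C/c1cc(OC)c(OCc2ccccc2)c(OC)c1
F2 | step 7 | (R)-4-[4-(benzyloxy)-3,5-dimethoxyphenyl]-3-(methoxycarbonyl)butanoic acid | COC(=O)[C@@H](CC(=O)O)Cc1cc(OC)c(OCc2ccccc2)c(OC)c1
F3 | step 7 | (R)-4-[4-(benzyloxy)-3,5-dimethoxyphenyl]-3-(hydroxymethyl)butanoic acid | OC[C@@H](CC(=O)O)Cc1cc(OC)c(OCc2ccccc2)c(OC)c1
F4 | step 7 | (R)-4-[4-(benzyloxy)-3,5-dimethoxybenzyl]dihydrofuran-2(3H)-one | O=C1OC[C@@H](C1)Cc2cc(OC)c(OCc3ccccc3)c(OC)c2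
F5 | step 7 | lithium enolate of F4 | [Li+].[O-]C1OC[C@@H](C=1)Cc2cc(OC)c(OCc3ccccc3)c(OC)c2
F6 | step 3 | 4-(phenylselanyl)butanoic acid | OC(=O)CCC[Se]c1ccccc1
F7 | step 3 | (R)-4-benzyl-3-[4-(phenylselanyl)butanoyl]oxazolidin-2-one | O=C(CCC[Se]c1ccccc1)N2[C@H](Cc3ccccc3)COC2=O
F8 | step 3 | sodium Z-enolate of F7 | [Na+].[O-]/C(=C\CC[Se]c1ccccc1)N2[C@H](Cc3ccccc3)COC2=O
F9 | step 3 | (R)-4-benzyl-3-[(R)-2-[4-(benzyloxy)-3-methoxybenzyl]-4-(phenylselanyl)butanoyl]oxazolidin-2-one | c1ccc(cc1)[Se]CC[C@@H](Cc2ccc(OCc3ccccc3)c(OC)c2)C(=O)N4[C@H](Cc5ccccc5)COC4=O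
F10 | step 3 | selenoxide of F9 | O=[Se](c1ccccc1)CC[C@@H](Cc2ccc(OCc3ccccc3)c(OC)c2)C(=O)N4[C@H](Cc5ccccc5)COC4=O
F11 | step 4 | (R)-2-[4-(benzyloxy)-3-methoxybenzyl]but-3-en-1-ol | C=C[C@@H](Cc1ccc(OCc2ccccc2)c(OC)c1)CO
F12 | step 4 | (R)-2-[4-(benzyloxy)-3-methoxybenzyl]but-3-enal | C=C[C@@H](Cc1ccc(OCc2ccccc2)c(OC)c1)C=O
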